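**Retrosynthetic overview**

- The succinimide comes last, from an Evans syn-aldol at C12–C13 on a decalin aldehyde followed by ammonolysis; the 2α-chloride comes from SN2 inversion of a 2β-alcohol, and both ring carbinols from α-face hydride reduction of a 2,6-dione.
- Ring B (C5–C6–C7–C8–C9–C10) is closed by a type-2 carbonyl-ene reaction (C6–C7) that also makes the C8=C17 methylene; the second C4 methyl is then added by a cuprate to the C4=C5–C6=O enone, which sets C5 in the real decalin.
- Ring A (C1–C2–C3–C4–C5–C10) is closed first, by a vinylogous Dieckmann condensation forming C2–C3. The enabling feature is the 1,5-relationship of the C2 and C6 oxygens across C3–C4=C5: with C6 as an ester conjugated to a C4=C5 isopropylidene, the C3 methyl is a vinylogous ester α-position and attacks a C2 ester on the C10 acetate arm.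
- C9 and C10 come from (+)-verbenone: cuprate addition anti to the CMe2 bridge sets C10, cyclobutane fragmentation unveils the C9 isopropenyl (C8, C7, C17), and oxidative cleavage of the remaining temporary six-membered ring (C6–C12) gives the C6 ester and the C11–C12 chain.
- Ring order: temporary carbocycle (from verbenone, cleaved in step 6), ring A (step 9), ring B (step 12), imide ring (step 22).

Key step: step 9

Remarks on the chemistry: atom numbers are labdane numbers of the target (Cl on C2, gem-dimethyl on C4, OH on C6 and C12, C8=C17, imide carbons C13–C16). (1R,5R)-(+)-Verbenone is taken as commercial; it is otherwise one allylic oxidation from (1R)-(+)-α-pinene.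

**Route**

Step 1
Reactants: 1 (1R,5R)-(+)-verbenone
Product: 2 4-(bromomethyl)-6,6-dimethylbicyclo[3.1.1]hept-3-en-2-one (bridgeheads as in 1)
Conditions: NBS, AIBN (cat.), PhCF3, reflux
Reagents that add atoms: N-bromosuccinimide, O=C1CCC(=O)N1Br
Why: Wohl–Ziegler allylic bromination; only the vinylic methyl gives a radical conjugated with the enone, since the allylic bridgehead C–H cannot delocalise, and no stereocentre is touched.

Step 2
Reactants: 2 bromomethyl enone
Product: 3 methyl 2-(6,6-dimethyl-4-oxobicyclo[3.1.1]hept-2-en-2-yl)acetate (bridgeheads as in 1)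
Conditions: Pd(PPh3)4 (cat.), CO (3 atm), MeOH, iPr2NEt, THF, 45 °C
Reagents that add atoms: carbon monoxide, [C-]#[O+]; methanol, CO
Why: Palladium-catalysed alkoxycarbonylation of an allylic halide through a π-allylpalladium intermediate; CO inserts at the primary terminus so the enone stays conjugated, giving the C1–C2 ester arm.

Step 3
Reactants: 3 enone ester; 4 acetone
Product: 6 pinanone aldol (methyl and CH2CO2Me on C10; C(OH)Me2 on C5), via trimethylsilyl enol ether 5 (not isolated)
Conditions: Me2CuLi, Me3SiCl, THF, −78 °C; then acetone, TiCl4, CH2Cl2, −78 °C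
Reagents that add atoms: lithium dimethylcuprate, [Li+].C[Cu-]C; chlorotrimethylsilane, C[Si](C)(C)Cl (silicon in intermediate 5 only)
Why: Cuprate conjugate addition to a verbenone-type enone occurs anti to the CMe2 bridge and so sets C10 (methyl on the CH2-bridge face, ester arm on the CMe2-bridge face); the C5=C6 silyl enol ether forms regiospecifically because the other α-carbon is a bridgehead, and it adds to acetone in a Mukaiyama aldol whose C5 stereocentre is transient.

Step 4
Reactants: 6 pinanone aldol
Product: 8 methyl 2-[1-methyl-3-oxo-2-(propan-2-ylidene)-6-(prop-1-en-2-yl)cyclohexyl]acetate (methyl and isopropenyl trans), via dienol acetate 7 (not isolated)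
Conditions: BF3·OEt2, Zn(OAc)2, Ac2O, 0 °C to rt; then K2CO3, MeOH, rt
Reagents that add atoms: acetic anhydride, CC(=O)OC(C)=O (acetyl in intermediate 7 only)
Why: Acid-promoted dehydration of the tertiary aldol and cleavage of the cyclobutane bond between the bridgehead α-carbon and CMe2 (the fragmentation known for nopinone- and verbanone-type ketones) give a tertiary cation that loses a proton to the C9 isopropenyl group; the enol is trapped as its acetate and methanolysis returns the conjugated ketone, with C9 and C10 untouched.

Step 5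
Reactants: 8 isopropylidene cyclohexanone
Product: 10 α'-ketol (OH on C12; either epimer), via lithium enolate 9 (not isolated)
Conditions: LiN(iPr)2, THF, −78 °C; then 2-(phenylsulfonyl)-3-phenyloxaziridine, −78 °C
Reagents that add atoms: 2-(phenylsulfonyl)-3-phenyloxaziridine, O=S(=O)(c1ccccc1)N1OC1c1ccccc1; lithium diisopropylamide, [Li]N(C(C)C)C(C)C (lithium in intermediate 9 only)
Why: Kinetic α'-deprotonation of an alkylidene ketone at its only CH2 next to the carbonyl (as with pulegone), followed by Davis enolate hydroxylation; the carbinol configuration is irrelevant.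

Step 6
Reactants: 10 α'-ketol
Product: 11 dimethyl 3-methyl-3-(2-methyl-5-oxopent-1-en-3-yl)-2-(propan-2-ylidene)pentanedioate
Conditions: Pb(OAc)4, MeOH–benzene, 0 °C
Reagents that add atoms: methanol, CO
Why: Lead tetraacetate cleavage of an α-hydroxy ketone in methanol turns the ketone carbon into a methyl ester (C6) and the carbinol carbon into an aldehyde (C12), opening the temporary ring without touching C9 or C10.

Step 7
Reactants: 11 diester aldehyde
Product: 12 dimethyl 3-(5-hydroxy-2-methylpent-1-en-3-yl)-3-methyl-2-(propan-2-ylidene)pentanedioate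
Conditions: NaBH4, MeOH, −20 °C
Reagents that add atoms: none
Why: Chemoselective borohydride reduction of the aldehyde in the presence of two esters.

Step 8
Reactants: 12 primary alcohol
Product: 13 tert-butyldimethylsilyl ether of 12
Conditions: t-BuMe2SiCl, imidazole, DMF, rt
Reagents that add atoms: tert-butyldimethylsilyl chloride, CC(C)(C)[Si](C)(C)Cl
Why: Standard silylation of a primary alcohol, protecting C12–O through to step 18.

Step 9
Reactants: 13 acyclic diester
Product: 14 methyl 6-[5-(tert-butyldimethylsilyloxy)-2-methylpent-1-en-3-yl]-2,6-dimethyl-4-oxocyclohex-1-ene-1-carboxylate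
Conditions: KN(SiMe3)2 (2.3 equiv), THF, −78 to −20 °C; AcOH, −78 °C
Reagents that add atoms: none
Why: KN(SiMe3)2 removes a γ-proton from a methyl of the C5=C4 isopropylidene ester, and the extended enolate attacks the C2 ester carbonyl of the C10 acetate arm through its γ-carbon C3, expelling methoxide; deprotonation of the product to a delocalised dienolate drives the equilibrium. The closest known reaction type is the Dieckmann (intramolecular Claisen) condensation run through a vinylogous ester enolate, as in γ-acylations of senecioate-type dienolates. Ring A (C1, C2, C3, C4, C5, C10) closes in a 6-exo-trig nucleophilic acyl substitution, the C2 carbonyl being exocyclic to the forming ring and the nucleophile the γ-terminus of the dienolate. No stereocentre is formed, and C9 and C10 are not enolisable and stay intact. The step needs γ- rather than α-acylation and reaction of the dienolate rather than of the C1 ester enolate: α-attack (C5 on C2) or attack of the C1 enolate on C6 would give a four-membered ring, so only the C3-to-C2 closure is productive. The cold AcOH quench protonates C3 kinetically, giving the β,γ-unsaturated keto ester with C4=C5 still conjugated to the C6 ester, as the next steps require.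

Step 10
Reactants: 14 keto enoate
Product: 15 diol (C2 carbinol as an epimer mixture; allylic CH2OH at C6)
Conditions: iBu2AlH (5 equiv), CH2Cl2, −78 to 0 °C
Reagents that add atoms: none
Why: iBu2AlH reduces the ketone and, by 1,2-reduction, the conjugated ester to the allylic alcohol; the C2 configuration is irrelevant because it is re-oxidised in step 15.

Step 11
Reactants: 15 diol
Product: 16 4-hydroxy-2,6-dimethyl-6-[5-(tert-butyldimethylsilyloxy)-2-methylpent-1-en-3-yl]cyclohex-1-ene-1-carbaldehyde
Conditions: MnO2, CH2Cl2, rt
Reagents that add atoms: none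
Why: Manganese dioxide oxidises only the allylic primary alcohol (a β-cyclogeraniol-type oxidation) and leaves the non-allylic C2 carbinol.

Step 12
Reactants: 16 enal
Product: 17 bicyclic diene diol (rings A and B; C4=C5 and C8=C17; OH at C2 and C6 as epimer mixtures; CH2CH2OSi on C9)
Conditions: Me2AlCl (3 equiv), CH2Cl2, −78 to −30 °C
Reagents that add atoms: none
Why: Type-2 intramolecular carbonyl-ene reaction (Snider): the Me2AlCl-bound aldehyde carbon C6 is attacked by the CH2 terminus (C7) of the isopropenyl group with transfer of an allylic hydrogen from its methyl, closing ring B through a chair with the C11 chain equatorial and creating the C8=C17 methylene; C9 and C10 fix the ring fusion, and the C6 configuration is irrelevant because it is oxidised next.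

Step 13
Reactants: 17 diene diol
Product: 18 C4=C5–C6=O enone with free C2 carbinol
Conditions: MnO2, CH2Cl2, rt
Reagents that add atoms: none
Why: Manganese dioxide oxidises only the allylic C6 carbinol, which avoids the tautomerisable 2,6-dioxo-4-ene system.

Step 14
Reactants: 18 hydroxy enone
Product: 19 4,4-dimethyl trans-fused 6-ketone (5α-H) with free C2 carbinol
Conditions: Me2CuLi (5 equiv), BF3·OEt2, Et2O, −78 to −40 °C; AcOH, −78 °C
Reagents that add atoms: lithium dimethylcuprate, [Li+].C[Cu-]C
Why: Cuprate conjugate addition to a β,β-disubstituted alkylidene ketone (as in pulegone to tert-butyl ketone) creates the C4 gem-dimethyl carbon; the C5=C6 enolate is protonated on its α-face because the β-face is shielded by the axial C10 methyl and the C4 β-methyl, which sets the trans ring fusion.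

Step 15
Reactants: 19 hydroxy ketone
Product: 20 2,6-dione
Conditions: Dess–Martin periodinane, NaHCO3, CH2Cl2, 0 °C
Reagents that add atoms: none
Why: Buffered Dess–Martin oxidation of the C2 carbinol under conditions that should not move the exocyclic alkene into conjugation or epimerise C5.

Step 16
Reactants: 20 dione
Product: 21 2β,6β-diol
Conditions: NaBH4, CeCl3·7H2O, MeOH, −40 to 0 °C
Reagents that add atoms: none
Why: Luche-type hydride reduction; at both carbonyls the β-face is blocked by the syn-axial C10 methyl and C4 β-methyl, so hydride arrives from the α-face and gives the axial 2β and 6β alcohols.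

Step 17
Reactants: 21 diol
Product: 22 2α-chloro-6β-ol silyl ether
Conditions: PPh3, CCl4, pyridine, ClCH2CH2Cl, 50 °C
Reagents that add atoms: tetrachloromethane, ClC(Cl)(Cl)Cl
Why: Appel reaction with SN2 inversion turns the 2β-alcohol into the equatorial 2α-chloride; the 6β-hydroxyl, axial and next to the fully flanked C5, should not undergo displacement.

Step 18
Reactants: 22 silyl ether
Product: 23 2α-chloro-6β,12-diol
Conditions: Bu4NF, AcOH, THF, rt
Reagents that add atoms: none
Why: Buffered fluoride cleavage of the primary silyl ether.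

Step 19
Reactants: 23 diol
Product: 24 C12 aldehyde with free 6β-hydroxyl
Conditions: TEMPO (cat.), PhI(OAc)2, CH2Cl2, rt
Reagents that add atoms: none
Why: The TEMPO/PhI(OAc)2 system oxidises primary alcohols selectively over a hindered axial secondary alcohol.

Step 20
Reactants: 25 (R)-4-benzyl-1,3-oxazolidin-2-one; 26 methyl 4-chloro-4-oxobutanoate
Product: 28 (R)-4-benzyl-3-(4-methoxy-4-oxobutanoyl)-1,3-oxazolidin-2-one, via N-lithio oxazolidinone 27 (not isolated)
Conditions: n-BuLi, THF, −78 °C; then 26, −78 to 0 °C
Reagents that add atoms: n-butyllithium, [Li]CCCC (lithium in intermediate 27 only)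
Why: Standard N-acylation of a lithiated Evans auxiliary with an acid chloride.

Step 21
Reactants: 24 aldehyde; 28 imide
Product: 30 syn-aldol adduct (12S,13R), via Z-dibutylboron enolate 29 (not isolated)
Conditions: 28 (2.2 equiv), Bu2BOTf, iPr2NEt, CH2Cl2, 0 °C; then 24, −78 to 0 °C; pH 7 buffer, MeOH, H2O2
Reagents that add atoms: dibutylboron triflate, CCCCB(CCCC)OS(=O)(=O)C(F)(F)F (boron and butyl groups in intermediate 29 only)
Why: Evans syn-aldol through the Z-boron enolate and a Zimmerman–Traxler chair; the (R)-benzyl auxiliary sets C12 (S) and C13 (R) under reagent control, and excess enolate allows for the free hindered 6β-hydroxyl.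

Step 22
Reactants: 30 aldol adduct
Product: 32 haterumaimide F, via primary amide 31 (not isolated)
Conditions: NH3 (7 M in MeOH), 0 °C to rt
Reagents that add atoms: ammonia, N
Why: Ammonolysis of the N-acyl oxazolidinone gives the primary amide, whose nitrogen closes onto the methyl ester in a 5-exo-trig acyl substitution (aspartimide-type) to form the succinimide under conditions mild enough to keep C13.

**Compound list**

1 | (1R,5R)-(+)-verbenone | CC1=CC(=O)[C@@H]2C[C@H]1C2(C)C | starting material
2 | 4-(bromomethyl)-6,6-dimethylbicyclo[3.1.1]hept-3-en-2-one, bridgeheads as in 1 | BrCC1=CC(=O)[C@@H]2C[C@H]1C2(C)C | intermediate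
3 | methyl 2-(6,6-dimethyl-4-oxobicyclo[3.1.1]hept-2-en-2-yl)acetate, bridgeheads as in 1 | COC(=O)CC1=CC(=O)[C@@H]2C[C@H]1C2(C)C | intermediate
4 | acetone | CC(C)=O | starting material
5 | trimethylsilyl enol ether of the 1,4-methyl adduct of 3 (new methyl on the CH2-bridge face) | C[Si](C)(C)OC1=C[C@](C)(CC(=O)OC)[C@H]2C[C@@H]1C2(C)C | intermediate
6 | pinanone aldol: methyl 2-[3-(2-hydroxypropan-2-yl)-2,6,6-trimethyl-4-oxobicyclo[3.1.1]hept-2-yl]acetate | O=C1[C@@H](C(C)(C)O)[C@](C)(CC(=O)OC)[C@H]2C[C@@H]1C2(C)C | intermediate
7 | dienol acetate of 8 (enol acetate toward C12) | CC(=O)OC1=CC[C@@H](C(C)=C)[C@@](C)(CC(=O)OC)C1=C(C)C | intermediate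
8 | methyl 2-[1-methyl-3-oxo-2-(propan-2-ylidene)-6-(prop-1-en-2-yl)cyclohexyl]acetate, methyl and isopropenyl trans | O=C1C(=C(C)C)[C@](C)(CC(=O)OC)[C@H](C(C)=C)CC1 | intermediate
9 | lithium enolate of 8 toward C12 | [Li]OC1=CC[C@@H](C(C)=C)[C@@](C)(CC(=O)OC)C1=C(C)C | intermediate
10 | α'-ketol of 8 (OH on C12, carbinol configuration not controlled) | O=C1C(=C(C)C)[C@](C)(CC(=O)OC)[C@H](C(C)=C)CC1O | intermediate
11 | dimethyl 3-methyl-3-(2-methyl-5-oxopent-1-en-3-yl)-2-(propan-2-ylidene)pentanedioate | COC(=O)C(=C(C)C)[C@](C)(CC(=O)OC)[C@H](C(C)=C)CC=O | intermediate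
12 | dimethyl 3-(5-hydroxy-2-methylpent-1-en-3-yl)-3-methyl-2-(propan-2-ylidene)pentanedioate | COC(=O)C(=C(C)C)[C@](C)(CC(=O)OC)[C@H](C(C)=C)CCO | intermediate
13 | tert-butyldimethylsilyl ether of 12 | COC(=O)C(=C(C)C)[C@](C)(CC(=O)OC)[C@H](C(C)=C)CCO[Si](C)(C)C(C)(C)C | intermediate
14 | methyl 6-[5-(tert-butyldimethylsilyloxy)-2-methylpent-1-en-3-yl]-2,6-dimethyl-4-oxocyclohex-1-ene-1-carboxylate | COC(=O)C1=C(C)CC(=O)C[C@]1(C)[C@H](C(C)=C)CCO[Si](C)(C)C(C)(C)C | intermediate
15 | ring A diol: C6 allylic CH2OH and C2 carbinol (epimers) | OCC1=C(C)CC(O)C[C@]1(C)[C@H](C(C)=C)CCO[Si](C)(C)C(C)(C)C | intermediate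
16 | ring A enal with C2 carbinol (epimers) | O=CC1=C(C)CC(O)C[C@]1(C)[C@H](C(C)=C)CCO[Si](C)(C)C(C)(C)C | intermediate
17 | bicyclic diene diol: C4=C5, C8=C17, OH at C2 and C6 (epimers), CH2CH2OSi on C9 | C=C1CC(O)C2=C(C)CC(O)C[C@]2(C)[C@H]1CCO[Si](C)(C)C(C)(C)C | intermediate
18 | C4=C5–C6=O enone with C2 carbinol (epimers) | C=C1CC(=O)C2=C(C)CC(O)C[C@]2(C)[C@H]1CCO[Si](C)(C)C(C)(C)C | intermediate
19 | 4,4-dimethyl trans-fused 6-ketone (5α-H) with C2 carbinol (epimers) | C=C1CC(=O)[C@H]2C(C)(C)CC(O)C[C@]2(C)[C@H]1CCO[Si](C)(C)C(C)(C)C | intermediate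
20 | 2,6-dione | C=C1CC(=O)[C@H]2C(C)(C)CC(=O)C[C@]2(C)[C@H]1CCO[Si](C)(C)C(C)(C)C | intermediate
21 | 2β,6β-diol | C=C1C[C@@H](O)[C@H]2C(C)(C)C[C@@H](O)C[C@]2(C)[C@H]1CCO[Si](C)(C)C(C)(C)C | intermediate
22 | 2α-chloro-6β-ol, C12 silyl ether | C=C1C[C@@H](O)[C@H]2C(C)(C)C[C@H](Cl)C[C@]2(C)[C@H]1CCO[Si](C)(C)C(C)(C)C | intermediate
23 | 2α-chloro-6β,12-diol | C=C1C[C@@H](O)[C@H]2C(C)(C)C[C@H](Cl)C[C@]2(C)[C@H]1CCO | intermediate
24 | 2α-chloro-6β-hydroxy C12 aldehyde | C=C1C[C@@H](O)[C@H]2C(C)(C)C[C@H](Cl)C[C@]2(C)[C@H]1CC=O | intermediate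
25 | (R)-4-benzyl-1,3-oxazolidin-2-one | O=C1N[C@H](Cc2ccccc2)CO1 | starting material
26 | methyl 4-chloro-4-oxobutanoate | COC(=O)CCC(Cl)=O | starting material
27 | N-lithio salt of 25 | [Li]N1[C@H](Cc2ccccc2)COC1=O | intermediate
28 | (R)-4-benzyl-3-(4-methoxy-4-oxobutanoyl)-1,3-oxazolidin-2-one | COC(=O)CCC(=O)N1[C@H](Cc2ccccc2)COC1=O | intermediate
29 | Z-dibutylboron enolate of 28 | CCCCB(CCCC)O/C(=C\CC(=O)OC)N1[C@H](Cc2ccccc2)COC1=O | intermediate
30 | syn-aldol adduct (12S,13R) with methyl ester and oxazolidinone | C=C1C[C@@H](O)[C@H]2C(C)(C)C[C@H](Cl)C[C@]2(C)[C@H]1C[C@H](O)[C@@H](CC(=O)OC)C(=O)N1[C@H](Cc2ccccc2)COC1=O | intermediate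
31 | primary amide methyl ester | C=C1C[C@@H](O)[C@H]2C(C)(C)C[C@H](Cl)C[C@]2(C)[C@H]1C[C@H](O)[C@@H](CC(=O)OC)C(N)=O | intermediate
32 | haterumaimide F (2α-Cl, 5α-H, 6β-OH, 9α-H, 10β-CH3, 12S, 13R) | C=C1C[C@@H](O)[C@H]2C(C)(C)C[C@H](Cl)C[C@]2(C)[C@H]1C[C@H](O)[C@H]1CC(=O)NC1=O | target

**Step count and risks**

Total steps: 22. Longest linear sequence: 21 (steps 1–19, 21, 22).

Steps most likely to fail:

1. Step 12 (ene closure of ring B on the enal). The alkene may attack the enal β-carbon C4 instead of the carbonyl carbon, the doubly allylic C6 aluminium alkoxide may ionise, or Prins-type proton loss may give endocyclic alkenes. Fallback, setting out from 16 and returning at 20: conjugate methylation of the enal with Me2CuLi/Me3SiCl, hydrolysis of the silyl enol ether and base equilibration at C5 (with separation of the C5 epimers if needed) would give the saturated trans aldehyde F1. Its type-2 carbonyl-ene cyclisation with Me2AlCl, a saturated aldehyde as in the classical cases, would give the 6β-hydroxy decalin F2. Dess–Martin oxidation of both carbinols of F2 then gives dione 20.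

2. Step 4 (one-pot dehydration and cyclobutane fragmentation). The tertiary C8 cation may be captured by acetate or by the neighbouring ester carbonyl (lactonisation), or may undergo Wagner–Meerwein shifts, instead of losing a proton. Fallback, setting out from 6 and returning at 8: dehydration of 6 with the Burgess reagent followed by DBU would give the conjugated isopropylidene pinanone F3. Nucleophile-assisted opening of its cyclobutane with Me3SiI at −20 °C and aqueous work-up would give the tertiary iodide F4. Separate elimination of HI from F4 with DBU toward the methyl groups then gives 8.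

3. Step 14 (cuprate addition to the tetrasubstituted enone in the decalin). Addition to the peri-hindered β-carbon may be slow, leaving room for deprotonation at C7 and migration of the exocyclic double bond into conjugation. Fallback, setting out from 17 and returning at 20: hydroxyl-directed Simmons–Smith cyclopropanation (Et2Zn, CH2I2) of the C4=C5 bond of the allylic alcohol would give the cyclopropane diol F5. Dess–Martin oxidation would give the cyclopropyl diketone F6. Reductive opening with Li in NH3/t-BuOH cleaves the C5–CH2 bond, turning the CH2 into the second C4 methyl with protonation of the C5 enolate from the α-face; Dess–Martin re-oxidation of any over-reduced carbinols then gives 20.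

Further compounds
F1 | step 12 | saturated trans aldehyde: 4,4-dimethyl ring A with C5–CHO (5α-H) and C2 carbinol | O=C[C@H]1C(C)(C)CC(O)C[C@]1(C)[C@H](C(C)=C)CCO[Si](C)(C)C(C)(C)C
F2 | step 12 | 4,4-dimethyl decalin 2,6-diol (6β-OH, C2 epimers), C8=C17 | C=C1C[C@@H](O)[C@H]2C(C)(C)CC(O)C[C@]2(C)[C@H]1CCO[Si](C)(C)C(C)(C)C
F3 | step 4 | isopropylidene pinanone: methyl 2-[2,6,6-trimethyl-4-oxo-3-(propan-2-ylidene)bicyclo[3.1.1]hept-2-yl]acetate | O=C1C(=C(C)C)[C@](C)(CC(=O)OC)[C@H]2C[C@@H]1C2(C)C
F4 | step 4 | tertiary iodide: methyl 2-[6-(2-iodopropan-2-yl)-1-methyl-3-oxo-2-(propan-2-ylidene)cyclohexyl]acetate | O=C1C(=C(C)C)[C@](C)(CC(=O)OC)[C@H](C(C)(C)I)CC1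
F5 | step 14 | C4–C5 cyclopropane diol (cyclopropane on the face of the C6 hydroxyl, not assigned) | C=C1CC(O)C23CC2(C)CC(O)C[C@]3(C)[C@H]1CCO[Si](C)(C)C(C)(C)C
F6 | step 14 | C4–C5 cyclopropyl 2,6-diketone | C=C1CC(=O)C23CC2(C)CC(=O)C[C@]3(C)[C@H]1CCO[Si](C)(C)C(C)(C)C
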